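The depside is divided at its aryl ester into a ring A acid and a ring B phenol, and everything rests on building ring A from a 2-pyrone instead of decorating an arene. Ring A carries the ester at C1, oxygen at C2, methoxy at C4, the side chain at C6 and hydrogen at C3 and C5; a 4-benzyloxy-6-alkyl-2-pyrone-5-carboxylate plus 1,1-dimethoxyethene supplies exactly this array. One thermal operation forms the C3–C4 and C5–C6 bonds, expels CO2 and methanol, and delivers the 2-O-benzyl/4-O-methyl pattern with no selective alkylation. The pyrone already holds the allyl ester and the dioxolane-masked 2-oxoheptyl chain. Ring B comes from orsellinic acid.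

Key step: step 5

Assumption: N-methoxy-N-methylhexanamide and orsellinic acid are taken as purchasable (the amide is otherwise one acylation away from hexanoyl chloride); the target has no stereocentre, and the transient bicycle 9 and the fallback alcohol F5 are racemic.

Step 1
Reactants: 1 allyl acetoacetate; 2 malonyl dichloride
Product: 3 allyl 4-hydroxy-6-methyl-2-oxo-2H-pyran-5-carboxylate
Conditions: CH2Cl2, 0 °C → reflux, slow N2 stream
Reagents that add atoms: none
Why: Acylative cyclocondensation, in which the enol of the keto ester is C-acylated at its α-carbon by one acyl chloride and O-acylated by the other, closes the 4-hydroxy-2-pyrone with the ester at C5 and the methyl group at C6, a known reaction of acetoacetates with malonyl dichloride that the allyl ester should tolerate.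

Step 2
Reactants: 3 allyl 4-hydroxy-6-methyl-2-oxo-2H-pyran-5-carboxylate
Product: 4 allyl 4-(benzyloxy)-6-methyl-2-oxo-2H-pyran-5-carboxylate
Conditions: BnOH, PPh3, diisopropyl azodicarboxylate, THF, 0 °C → rt
Reagents that add atoms: benzyl alcohol, OCc1ccccc1
Why: Mitsunobu etherification, in which the acidic 4-hydroxyl (a vinylogous carboxylic acid) protonates the phosphine–azodicarboxylate adduct and the pyronate is benzylated on O4 by the alkoxyphosphonium ion, is the established mode for 4-hydroxy-2-pyrones and avoids the C3-alkylation that benzyl halides and base can give.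

Step 3
Reactants: 4 allyl 4-(benzyloxy)-6-methyl-2-oxo-2H-pyran-5-carboxylate; 5 N-methoxy-N-methylhexanamide
Product: 6 allyl 4-(benzyloxy)-2-oxo-6-(2-oxoheptyl)-2H-pyran-5-carboxylate
Conditions: LiN(SiMe3)2 (1.2 equiv), THF, −78 °C; then 5, −78 → −20 °C; AcOH, −78 °C
Reagents that add atoms: none
Why: Lateral deprotonation followed by Weinreb ketone synthesis should work because the 6-methyl protons are vinylogous to both the C5 ester and the lactone carbonyl, and the exocyclic anion adds once to the amide to give a chelated adduct that releases the ketone only on the cold acidic quench, so that neither a second deprotonation nor lactonisation of a ketone enolate onto the C5 ester can interfere.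

Step 4
Reactants: 6 allyl 4-(benzyloxy)-2-oxo-6-(2-oxoheptyl)-2H-pyran-5-carboxylate
Product: 7 allyl 4-(benzyloxy)-2-oxo-6-[(2-pentyl-1,3-dioxolan-2-yl)methyl]-2H-pyran-5-carboxylate
Conditions: Me3SiOCH2CH2OSiMe3, Me3SiOSO2CF3 (5 mol %), CH2Cl2, −78 → −20 °C; pyridine quench
Reagents that add atoms: 1,2-bis(trimethylsilyloxy)ethane, C[Si](C)(C)OCCO[Si](C)(C)C
Why: Noyori ketalisation is aprotic and runs below 0 °C, so the dioxolane should form without cleavage of the C4 enol ether or acid-induced enol-lactonisation of the keto ester, and it removes the acidic CH2–C=O unit that would otherwise quench the ketene acetal in step 5.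

Step 5
Reactants: 7 allyl 4-(benzyloxy)-2-oxo-6-[(2-pentyl-1,3-dioxolan-2-yl)methyl]-2H-pyran-5-carboxylate; 8 1,1-dimethoxyethene
Product: 11 allyl 2-(benzyloxy)-4-methoxy-6-[(2-pentyl-1,3-dioxolan-2-yl)methyl]benzoate, via bridged lactone cycloadduct 9 (not isolated), via gem-dimethoxy cyclohexadiene 10 (not isolated)
Conditions: 8 (5 equiv), toluene, sealed tube, 120–140 °C
Reagents that add atoms: none
Why: The electron-rich CH2 terminus of the ketene acetal should bond to pyrone C6, the β-carbon of the C5 acrylate unit, and the acetal carbon to C3, giving the bridged lactone 9 in an asynchronous inverse-electron-demand Diels–Alder reaction. Ring A is thereby closed in the [4+2] mode across pyrone C3 and C6, after which cycloreversion of 9 expels CO2 to give diene 10 and 1,2-elimination of methanol aromatises it. The closest known reaction type is the cycloaddition of 2-pyrone carboxylates such as coumalate esters with 1,1-dialkoxyethenes, which gives para-alkoxybenzoates in the same sense. No stereocentre survives, since the two bridgehead centres of 9 are erased on aromatisation. The selectivity needed is regiochemical, methoxy para to the ester, and it is secured by the polarisation of the diene: C6 is electrophilic through the C5 ester and the lactone, while C3 is the enolate terminus made electron-rich by the 4-benzyloxy group. The dioxolane keeps an acidic keto-methylene away from the acid-sensitive dienophile, and a benzyl ether, unlike an allyl ether, cannot rearrange at this temperature.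

Step 6
Reactants: 11 allyl 2-(benzyloxy)-4-methoxy-6-[(2-pentyl-1,3-dioxolan-2-yl)methyl]benzoate
Product: 12 2-(benzyloxy)-4-methoxy-6-[(2-pentyl-1,3-dioxolan-2-yl)methyl]benzoic acid
Conditions: Pd(PPh3)4 (5 mol %), morpholine, THF, rt; aqueous citric acid work-up (pH 4–5)
Reagents that add atoms: none
Why: Tsuji–Trost deallylation, in which zerovalent palladium ionises the allyl ester to a π-allyl complex that morpholine intercepts, should free the di-ortho-substituted acid under neutral conditions that leave the dioxolane, the benzyl ether and the methyl ether untouched.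

Step 7
Reactants: 13 2,4-dihydroxy-6-methylbenzoic acid (orsellinic acid)
Product: 14 benzyl 2,4-dihydroxy-6-methylbenzoate
Conditions: BnBr, KHCO3, DMF, rt
Reagents that add atoms: benzyl bromide, BrCc1ccccc1
Why: Carboxylate alkylation (SN2 esterification) should be selective because hydrogen carbonate deprotonates only the acid, and room temperature keeps the acid below the point at which it decarboxylates.

Step 8
Reactants: 14 benzyl 2,4-dihydroxy-6-methylbenzoate
Product: 15 benzyl 4-(allyloxy)-2-hydroxy-6-methylbenzoate
Conditions: allyl bromide (1.05 equiv), K2CO3, acetone, rt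
Reagents that add atoms: allyl bromide, C=CCBr
Why: Williamson etherification should take place at the 4-hydroxyl alone, which is the more acidic and unhindered phenol, whereas the 2-hydroxyl is held in a hydrogen bond to the ester carbonyl.

Step 9
Reactants: 15 benzyl 4-(allyloxy)-2-hydroxy-6-methylbenzoate
Product: 16 benzyl 4-(allyloxy)-2-methoxy-6-methylbenzoate
Conditions: MeI, K2CO3, DMF, 40 °C
Reagents that add atoms: iodomethane, CI
Why: Williamson etherification under more forcing conditions should methylate the remaining chelated 2-hydroxyl, the only nucleophilic site left, well below the temperature of an aromatic Claisen rearrangement of the allyl ether.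

Step 10
Reactants: 16 benzyl 4-(allyloxy)-2-methoxy-6-methylbenzoate; 5 N-methoxy-N-methylhexanamide
Product: 17 benzyl 4-(allyloxy)-2-methoxy-6-(2-oxoheptyl)benzoate
Conditions: LiN(iPr)2 (1.1 equiv), THF, −78 °C; then 5, −78 → −40 °C; AcOH, −78 °C
Reagents that add atoms: none
Why: Lateral lithiation of an ortho-toluate followed by Weinreb ketone synthesis should work because the ester-activated methyl group is by far the most acidic site, the flanking 2-methoxy and 6-methyl groups shield the ester from self-condensation, and the benzylic anion adds only once to the amide.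

Step 11
Reactants: 17 benzyl 4-(allyloxy)-2-methoxy-6-(2-oxoheptyl)benzoate
Product: 18 benzyl 4-hydroxy-2-methoxy-6-(2-oxoheptyl)benzoate
Conditions: Pd(PPh3)4 (3 mol %), morpholine, THF, rt
Reagents that add atoms: none
Why: Tsuji–Trost deallylation of the aryl allyl ether by zerovalent palladium with morpholine as allyl acceptor should free the phenol, while the benzyl ester is inert and the ketone is not enolised by the weak amine base.

Step 12
Reactants: 12 2-(benzyloxy)-4-methoxy-6-[(2-pentyl-1,3-dioxolan-2-yl)methyl]benzoic acid; 18 benzyl 4-hydroxy-2-methoxy-6-(2-oxoheptyl)benzoate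
Product: 19 benzyl 4-({2-(benzyloxy)-4-methoxy-6-[(2-pentyl-1,3-dioxolan-2-yl)methyl]benzoyl}oxy)-2-methoxy-6-(2-oxoheptyl)benzoate
Conditions: N,N'-dicyclohexylcarbodiimide, 4-(dimethylamino)pyridine (0.2 equiv), CH2Cl2, 0 °C → rt
Reagents that add atoms: none
Why: Steglich esterification should transfer the carbodiimide-activated acyl group to the unhindered, acidic 4-hydroxyl of ring B, while the dioxolane on ring A blocks the enol-lactonisation to an isocoumarin that an activated 2-(2-oxoalkyl)benzoic acid would undergo.

Step 13
Reactants: 19 benzyl 4-({2-(benzyloxy)-4-methoxy-6-[(2-pentyl-1,3-dioxolan-2-yl)methyl]benzoyl}oxy)-2-methoxy-6-(2-oxoheptyl)benzoate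
Product: 20 benzyl 4-{[2-(benzyloxy)-4-methoxy-6-(2-oxoheptyl)benzoyl]oxy}-2-methoxy-6-(2-oxoheptyl)benzoate
Conditions: 1 M aqueous HCl, THF, rt
Reagents that add atoms: water, O
Why: Acid-catalysed ketal hydrolysis through the oxocarbenium ion should return the ring A ketone at room temperature, conditions under which the benzyl ether, the benzyl ester and the diaryl ester are stable and no free acid or phenol is yet present to complicate matters.

Step 14
Reactants: 20 benzyl 4-{[2-(benzyloxy)-4-methoxy-6-(2-oxoheptyl)benzoyl]oxy}-2-methoxy-6-(2-oxoheptyl)benzoate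
Product: 21 4-{[2-hydroxy-4-methoxy-6-(2-oxoheptyl)benzoyl]oxy}-2-methoxy-6-(2-oxoheptyl)benzoic acid (CNP0177576.0)
Conditions: H2 (1 atm), 10% Pd/C, EtOAc, rt
Reagents that add atoms: none
Why: Catalytic hydrogenolysis should cleave the ring A benzyl ether and the ring B benzyl ester in one neutral operation that the depside ester and the two aliphatic ketones tolerate.

Compound list
1 | allyl acetoacetate | CC(=O)CC(=O)OCC=C | starting material
2 | malonyl dichloride | O=C(Cl)CC(Cl)=O | starting material
3 | allyl 4-hydroxy-6-methyl-2-oxo-2H-pyran-5-carboxylate | CC1=C(C(=O)OCC=C)C(O)=CC(=O)O1 | intermediate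
4 | allyl 4-(benzyloxy)-6-methyl-2-oxo-2H-pyran-5-carboxylate | CC1=C(C(=O)OCC=C)C(OCc2ccccc2)=CC(=O)O1 | intermediate
5 | N-methoxy-N-methylhexanamide | CCCCCC(=O)N(C)OC | starting material
6 | allyl 4-(benzyloxy)-2-oxo-6-(2-oxoheptyl)-2H-pyran-5-carboxylate | CCCCCC(=O)CC1=C(C(=O)OCC=C)C(OCc2ccccc2)=CC(=O)O1 | intermediate
7 | allyl 4-(benzyloxy)-2-oxo-6-[(2-pentyl-1,3-dioxolan-2-yl)methyl]-2H-pyran-5-carboxylate | O=C1C=C(OCc2ccccc2)C(C(=O)OCC=C)=C(CC2(CCCCC)OCCO2)O1 | intermediate
8 | 1,1-dimethoxyethene | C=C(OC)OC | starting material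
9 | allyl 5-(benzyloxy)-8,8-dimethoxy-3-oxo-1-[(2-pentyl-1,3-dioxolan-2-yl)methyl]-2-oxabicyclo[2.2.2]oct-5-ene-6-carboxylate (racemic, not isolated) | O=C1OC2(CC3(CCCCC)OCCO3)CC(OC)(OC)C1C(OCc1ccccc1)=C2C(=O)OCC=C | intermediate
10 | allyl 6-(benzyloxy)-4,4-dimethoxy-2-[(2-pentyl-1,3-dioxolan-2-yl)methyl]cyclohexa-1,5-diene-1-carboxylate (not isolated) | COC1(OC)CC(CC2(CCCCC)OCCO2)=C(C(=O)OCC=C)C(OCc2ccccc2)=C1 | intermediate
11 | allyl 2-(benzyloxy)-4-methoxy-6-[(2-pentyl-1,3-dioxolan-2-yl)methyl]benzoate | C=CCOC(=O)c1c(OCc2ccccc2)cc(OC)cc1CC1(CCCCC)OCCO1 | intermediate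
12 | 2-(benzyloxy)-4-methoxy-6-[(2-pentyl-1,3-dioxolan-2-yl)methyl]benzoic acid | OC(=O)c1c(OCc2ccccc2)cc(OC)cc1CC1(CCCCC)OCCO1 | intermediate
13 | 2,4-dihydroxy-6-methylbenzoic acid (orsellinic acid) | Cc1cc(O)cc(O)c1C(=O)O | starting material
14 | benzyl 2,4-dihydroxy-6-methylbenzoate | Cc1cc(O)cc(O)c1C(=O)OCc1ccccc1 | intermediate
15 | benzyl 4-(allyloxy)-2-hydroxy-6-methylbenzoate | Cc1cc(OCC=C)cc(O)c1C(=O)OCc1ccccc1 | intermediate
16 | benzyl 4-(allyloxy)-2-methoxy-6-methylbenzoate | Cc1cc(OCC=C)cc(OC)c1C(=O)OCc1ccccc1 | intermediate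
17 | benzyl 4-(allyloxy)-2-methoxy-6-(2-oxoheptyl)benzoate | CCCCCC(=O)Cc1cc(OCC=C)cc(OC)c1C(=O)OCc1ccccc1 | intermediate
18 | benzyl 4-hydroxy-2-methoxy-6-(2-oxoheptyl)benzoate | CCCCCC(=O)Cc1cc(O)cc(OC)c1C(=O)OCc1ccccc1 | intermediate
19 | benzyl 4-({2-(benzyloxy)-4-methoxy-6-[(2-pentyl-1,3-dioxolan-2-yl)methyl]benzoyl}oxy)-2-methoxy-6-(2-oxoheptyl)benzoate | CCCCCC1(Cc2cc(OC)cc(OCc3ccccc3)c2C(=O)Oc2cc(CC(=O)CCCCC)c(C(=O)OCc3ccccc3)c(OC)c2)OCCO1 | intermediate
20 | benzyl 4-{[2-(benzyloxy)-4-methoxy-6-(2-oxoheptyl)benzoyl]oxy}-2-methoxy-6-(2-oxoheptyl)benzoate | CCCCCC(=O)Cc1cc(OC)cc(OCc2ccccc2)c1C(=O)Oc1cc(CC(=O)CCCCC)c(C(=O)OCc2ccccc2)c(OC)c1 | intermediate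
21 | 4-{[2-hydroxy-4-methoxy-6-(2-oxoheptyl)benzoyl]oxy}-2-methoxy-6-(2-oxoheptyl)benzoic acid | CCCCCC(=O)Cc1cc(OC)cc(O)c1C(=O)Oc1cc(CC(=O)CCCCC)c(C(=O)O)c(OC)c1 | target

Total step count: 14 (ring A acid, steps 1–6; ring B phenol, steps 7–11; union and finish, steps 12–14).
Longest linear sequence: 9 steps (steps 1–6, then 12–14).

Steps most likely to fail

The cycloaddition of step 5 carries the main risk. The diene is only moderately electron-poor because of the 4-benzyloxy donor, and its C6 terminus is shielded by the ketal-bearing substituent. At the temperature then needed, the ketene acetal may oligomerise, or may add to C4 with displacement of benzyloxide, before ring A closes. The fallback abandons the ring construction and runs from 13 back to 11 by arene chemistry. Compound 13 would be esterified with allyl bromide and KHCO3 in DMF to allyl 2,4-dihydroxy-6-methylbenzoate F1. The unchelated 4-hydroxyl would be methylated with one equivalent of MeI and K2CO3 in acetone to allyl 2-hydroxy-4-methoxy-6-methylbenzoate F2. The chelated 2-hydroxyl would be benzylated with BnBr and K2CO3 in DMF at 60 °C to allyl 2-(benzyloxy)-4-methoxy-6-methylbenzoate F3. Lateral lithiation with LiN(iPr)2 at −78 °C and acylation with 5 would give allyl 2-(benzyloxy)-4-methoxy-6-(2-oxoheptyl)benzoate F4, and the ketalisation of step 4 applied to F4 would deliver 11. This path depends on the selectivity of two successive phenol alkylations.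

The acylation of step 3 may fail because the exocyclic anion, stabilised by two carbonyl groups, adds too slowly to the amide, and on warming self-condensation of the anion with unreacted pyrone takes over. The fallback runs from 4 back to 6 and replaces the acyl donor by an aldehyde followed by oxidation. The anion of 4 would add to hexanal at −78 °C (aldol addition, acetic acid quench at that temperature) to give allyl 4-(benzyloxy)-6-(2-hydroxyheptyl)-2-oxo-2H-pyran-5-carboxylate F5. Dess–Martin oxidation in buffered CH2Cl2 would then return ketone 6.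

The esterification of step 12 may fail because transfer of the di-ortho-substituted acyl group is slow, so the O-acylisourea rearranges to the unreactive N-acylurea before the phenol is acylated. The fallback runs from 12 back to 19 through a preformed acyl halide made under neutral conditions. Acid 12 would be treated with 1-chloro-N,N,2-trimethylprop-1-en-1-amine in CH2Cl2 to give 2-(benzyloxy)-4-methoxy-6-[(2-pentyl-1,3-dioxolan-2-yl)methyl]benzoyl chloride F6. F6 would acylate phenol 18 in the presence of triethylamine and catalytic 4-(dimethylamino)pyridine to give 19.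

Further compounds
F1 | step 5 | allyl 2,4-dihydroxy-6-methylbenzoate | Cc1cc(O)cc(O)c1C(=O)OCC=C
F2 | step 5 | allyl 2-hydroxy-4-methoxy-6-methylbenzoate | Cc1cc(OC)cc(O)c1C(=O)OCC=C
F3 | step 5 | allyl 2-(benzyloxy)-4-methoxy-6-methylbenzoate | Cc1cc(OC)cc(OCc2ccccc2)c1C(=O)OCC=C
F4 | step 5 | allyl 2-(benzyloxy)-4-methoxy-6-(2-oxoheptyl)benzoate | CCCCCC(=O)Cc1cc(OC)cc(OCc2ccccc2)c1C(=O)OCC=C
F5 | step 3 | allyl 4-(benzyloxy)-6-(2-hydroxyheptyl)-2-oxo-2H-pyran-5-carboxylate (racemic) | CCCCCC(O)CC1=C(C(=O)OCC=C)C(OCc2ccccc2)=CC(=O)O1
F6 | step 12 | 2-(benzyloxy)-4-methoxy-6-[(2-pentyl-1,3-dioxolan-2-yl)methyl]benzoyl chloride | O=C(Cl)c1c(OCc2ccccc2)cc(OC)cc1CC1(CCCCC)OCCO1
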